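The ratio of X to Q charged in this flask, 0.900, is where the reckoning starts and what it carries to a second flask.

    L.X ⇌ D (K1 = 0.89, k1 = 0.089 s⁻¹)
    L + X → L.X (k2 = 680 L mol⁻¹ s⁻¹)
    Q ⇌ L, rate k3*(cs3 - [L]) while solid is left; crystals form when [L] > cs3 (cs3 = 3.9 mM, k3 = 0.022 s⁻¹)

Q 5.0 mM; X 4.50 mM; time 2.5 h

1. the state of affairs at 2.5 h: stopped, and by what, or still going (for what has run out or reacted, a solid counts together with what of it has only dissolved) (it is still moving / X has run out first / all of Q has reacted / forward and back rates have come level)
2. part of the Q that has turned into other species by 2.5 h (what has only dissolved does not count)
3. the L.X standing at 2.5 h, as a percentage of the Q charged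
4. the D standing at 2.5 h, as a percentage of the Q charged

- solid, in amounts per volume of the solution: Q
- at the start none of Q is in solution
- what has only dissolved of Q counts as not reacted
- the reaction counts as stopped when no species that holds the Q changes by six tenths of a point or more over the second half of the time
- run time (flask): 2.5 h

**Dissolving and capture.** Solid Q enters the solution as L, at a rate proportional to how far L stands below its solubility, and L then takes up X, one for one, to give L.X. At the start of this flask X removes L with a rate constant of 3.06 s⁻¹, faster than the 0.022 s⁻¹ of dissolving. With X as charged, L therefore stands near 0.0280 mM, below its solubility of 3.9 mM, and dissolving runs close to its top rate, 0.0858 mM s⁻¹; L rises as X falls, and this reckoning takes that top rate as holding until X is gone.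

**Closed form.** A constant rate integrates to a straight line, so X in this flask falls linearly and meets zero after 0.874 min, which is short against 2.5 h. X is thus the limiting reagent, and this reckoning commits to 90.0 % as the bound ceiling, the smaller of one and the X charged over the Q charged. The excess of 0.500 mM lies below the solubility, so it can stand dissolved as L, which counts as unreacted.

**Bound split.** L.X and D relax towards each other with a half-life of 0.0611 min, short against the time, so the bound material should stand at the balance where D over L.X equals 0.89. The ceiling then divides into 47.6 % L.X and 42.4 % D.

**Forecast and result.** The forecast reads X has run out first, with 90 % converted, 47.6 % L.X and 42.4 % D, on the ground that “capture of L is fast and dissolution takes only minutes”. The flask gives X has run out first, with 0 % of X left, 90.0 % converted, 47.6 % L.X and 42.4 % D.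

**Times compared.** Half of the making of L.X up to the asked time is done by 0.452 min, short against 2.5 h, and the relaxation half-life of 0.0611 min is shorter still. L.X in this flask reads 47.6 % at 0.250 h and 47.6 % at 2.50 h.

**Second flask.** With 12 mM of Q and X unchanged, the ceiling is 37.5 %, which divides into 19.8 % L.X and 17.7 % D. That flask gives 37.5 % converted, 19.8 % L.X and 17.7 % D, with 0 % of its X left.

The constants are invented; the rest is arithmetic.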